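Numbering used throughout: isochroman-1-one numbering (C1 lactone carbonyl, O2, C3, C4, C4a, C5–C8, C8a); C9 is the CH2O carbon on C3; ring A is the fused benzene, ring B the ester arene.

## The problem

Compound 30 is a 3,4-dihydroisocoumarin whose C3 is a hemiketal. Ring A is a fully substituted benzene (carboxyl C1 on C8a, OH on C8, the only ring hydrogen on C7, OMe on C6, Me on C5, side chain on C4a), and the C4(H)(Me)–C3(OH)(C9H2O) unit is tied back to C1 through O2. C9 carries a doubly ortho-substituted aryl ester (ring B, a 2,4-dihydroxy-5,6-dimethylbenzoate), so C3 is a masked α-acyloxy ketone.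

There are two stereocentres, C4 (S) and C3 (R), but only C4 has to be made. The lactol is the ring-chain tautomer of a keto acid, so C3 equilibrates and follows C4: its hydroxyl sits axial and anti to the C4 methyl, which is pseudoaxial to avoid the C5 methyl. C4 is benzylic and, once C3 is a ketone, α to a carbonyl. Base, hot acid or dehydration of the lactol to an isocoumarin would erase it, so the ketone has to appear late and be handled close to neutrality.

Of four phenolic oxygens exactly one, on C6, is methylated. C6–O and C8–O of ring A must therefore be told apart, and ring B must stay masked to the end. The hindered ester, the hemiketal and two electron-rich rings exclude strong nucleophiles, strong oxidants and strong Lewis acids late in the route.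

The enabling feature is that C1, C8a, C8, C7, C6, C5, C4a and C4 form one unbranched chain with oxygen on C1, C8 and C6 and methyls on C5 and C4. A C8a–C4a aldol condensation of a poly-β-carbonyl chain therefore closes ring A. If C1 and the C8 oxygen are held together in a dioxinone, the C6 hydroxyl is formed as the only free phenol.

## Retrosynthesis

**Ring B benzyl ethers (30 from 29).** The two O–benzyl bonds of ring B are cut last. Hydrogenolysis of 29 is neutral, touches neither the lactol nor the ester, and leaves only a filtration between the last reaction and 30. Acid-labile ethers were set aside because their removal would release an electrophile next to a free resorcinol.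

**Lactol (29 from 27 via 28).** The O2–C3 hemiketal bond and the two C–O bonds of the isopropylidene group are cut. Keto acid 28 closes to 29 by itself, so the real precursor is ketone 27, in which C1 and the C8 oxygen are still tied in the benzodioxinone. The forward step is an aqueous acid hydrolysis that must stop short of enolisation toward C4 and of dehydration of the lactol. An alkoxide opening of the dioxinone was not chosen for the main line, because it would have to precede the oxidation at C3 and would give up the protection of the carboxyl and the C8 phenol.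

**Oxidation state and methyl ether (27 from 26, 25, 24).** Ketone 27 comes from alcohol 26 by a non-basic oxidation. Alcohol 26 comes from silyl ether 25, and 25 from phenol 24 by methylation. These steps change only functional groups. They rely on 24 having a single free phenol, so methylation needs no selectivity, and on C3 being carried as a silyl ether until two steps before the lactol forms.

**Ring A (24 from 22), the key disconnection.** The C8a–C4a bond is cut and ring A is unravelled to the diketo-dioxinone 22. This removes the hexasubstituted arene in one stroke and replaces it by an open chain whose only fixed stereocentre is C4. The alternatives are to build the arene by electrophilic substitution or to buy it. Neither distinguishes C6–O from C8–O as directly, nor places five different substituents around the ring without regiochemical steps. The forward reaction must favour the C-aldol over pyranone formation and must not touch C4–H or the C3 silyloxy group.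

**C5–C4a bond (22 from 21, from 19 and 15).** The β-diketone of 22 is cut between C5 and C4a. The direct Claisen coupling of the dianion of 19 with Weinreb amide 14 would be two steps shorter. It was not chosen as the main line, because a secondary carbanion would have to attack an α-branched amide that is prone to enolisation and β-elimination of the silyloxy group. An aldol addition of dianion 20 to aldehyde 15, followed by oxidation of 21, forms the same bond with a much faster electrophile. The two new centres of 21 are lost on oxidation, so no selectivity is required.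

**C7–C6 bond (19 from 16 and 17).** Keto-dioxinone 19 is cut between C7 and C6 into the lithium dienolate of dioxinone 16 and propionyl chloride 17. Both are commercial and the γ-acylation of this dienolate is standard.

**C4–C3 bond and the C4 stereocentre (15 from 14, 13, 12, from 10 and 9).** Aldehyde 15 comes from Weinreb amide 14, which comes from 13 by silylation and from 12 by transamination. The C4–C3 bond of 12 is cut by an Evans syn aldol between the (R)-propionyl oxazolidinone 10 and the aroyloxyacetaldehyde 9. This sets C4 with auxiliary control and brings in C3, C9 and the ring B ester together. The C3 configuration that comes with it is irrelevant, since C3 is oxidised later. Transamination is placed before silylation because the free C3 hydroxyl directs the aluminium amide to the exocyclic carbonyl.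

**Ring B ester (9 from 7, from 5 and 6; 5 from 4, 3, 1).** Aldehyde 9 comes from allyl ester 7 by oxidative cleavage. Ester 7 is cut at the O–allyl bond into acid 5 and allyl bromide 6, so the hindered ester is made by carboxylate alkylation and not by acyl substitution. Acid 5 comes from 4,5-dimethylresorcinol 1 by formylation (3), benzylation (4) and oxidation.

## Roads not taken

Alternative 1: The cut is through the C9 ester C–O bond and the C1'–C6' bond of ring B. A ring A alcohol A1 (C3 still a methylene) would capture the acylketene released on heating the dimethyl diketo-dioxinone A2. Cs2CO3 and then acid would aromatise the triketo ester to A3, the C9 ester of the free dihydroxy acid.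
- Merits: the hindered ester is formed without activating a hindered acid, and ring B needs no protecting groups, which saves a benzylation. In this respect it is better than the chosen plan.
- Weak points: ring A, the harder ring, and the C4 centre on it would have to come from separate chemistry. The 1,1-disubstituted alkene next to the benzylic C4–H can move into conjugation under the carbonate conditions. The C3 methylene would have to be cleaved oxidatively in the presence of a free resorcinol.
- Comparison: the chosen plan gives up the protecting-group saving. In return it makes the crowded, regiochemically demanding ring by the aldol route and sets C4 by an auxiliary-controlled aldol on an open chain.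

Alternative 2: The cut is through C1–O2 and O2–C3. A 2-hydroxyindan-1-one A4 would be cleaved by H5IO6 between C1 and C3, and the new carboxyl would add to the freed ketone to give the tribenzyl lactol A5.
- Merits: the lactol appears in one step, C3 needs no protection or separate oxidation, and C4 is never α to a free ketone for long. The endgame is shorter and gentler than the chosen one.
- Weak points: A4 needs a pentasubstituted arene with C6–OMe and C8–OBn already differentiated, made by classical aromatic chemistry. It needs an asymmetric installation of the C4 methyl beside the C5 methyl, and an α-hydroxylation at a quaternary centre. The glycol-type cleavage must pass through the hydrate of a doubly ortho-substituted aryl ketone.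
- Comparison: the chosen plan has a longer endgame. Against that, the aldol aromatisation differentiates the two ring A oxygens without extra steps, and C4 is set by a well-understood acyclic aldol.

Alternative 3: The cut is through C5–C4a and C8–C8a. The 1,3-dimethoxy-1-silyloxypentadiene A6 would add to the chiral tert-butyl ynoate A7, and loss of methanol would give the salicylate A8 with C6–OMe and free C8–OH.
- Merits: it is convergent, the methyl ether arrives in place, and the tert-butyl ester falls to acid. On paper it is the shortest road.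
- Weak points: the C5–C4a bond must form intermolecularly between a methyl-bearing diene terminus and a β-carbon carrying a branched chain. β-Alkyl ynoates are slow dienophiles toward such dienes, which decompose on prolonged heating. The propargylic C4–H of A7 is prone to allene formation.
- Comparison: the chosen plan is longer but forms the same crowded bond region intramolecularly and at room temperature. It also keeps C4 next to an sp3 carbon until late.

Key step: step 13

Assumption: the C3 hemiketal configuration is taken to be the thermodynamic one set by ring-chain equilibration, which for (4S) is (3R) (hydroxyl axial, anti to the pseudoaxial C4 methyl).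

## Route

Step 1
Reactants: 1 4,5-dimethylresorcinol
Product: 3 2,4-dihydroxy-5,6-dimethylbenzaldehyde, via aryliminium chloride 2 (not isolated)
Conditions: POCl3, DMF, MeCN, 0 °C → rt; then H2O, 50 °C
Reagents that add atoms: N,N-dimethylformamide, CN(C)C=O; water, O
Why: Vilsmeier–Haack formylation; the free ring position para to one hydroxyl and ortho to the other is the most nucleophilic site of a resorcinol, as in the formylation of orcinol, and the iminium is hydrolysed on work-up.

Step 2
Reactants: 3 2,4-dihydroxy-5,6-dimethylbenzaldehyde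
Product: 4 2,4-bis(benzyloxy)-5,6-dimethylbenzaldehyde
Conditions: BnBr, K2CO3, DMF, 60 °C
Reagents that add atoms: benzyl bromide, BrCc1ccccc1
Why: Williamson etherification of both phenols; warming in DMF overcomes the hydrogen bond of the ortho hydroxyl.

Step 3
Reactants: 4 2,4-bis(benzyloxy)-5,6-dimethylbenzaldehyde
Product: 5 2,4-bis(benzyloxy)-5,6-dimethylbenzoic acid
Conditions: NaClO2, NaH2PO4, 2-methyl-2-butene, t-BuOH–THF–H2O, rt
Reagents that add atoms: sodium chlorite, [Na+].[O-]Cl=O
Why: Pinnick oxidation tolerates hindered aryl aldehydes and benzyl ethers; the alkene scavenger removes hypochlorous acid before it can chlorinate the electron-rich ring.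

Step 4
Reactants: 5 2,4-bis(benzyloxy)-5,6-dimethylbenzoic acid; 6 allyl bromide
Product: 7 allyl 2,4-bis(benzyloxy)-5,6-dimethylbenzoate
Conditions: K2CO3, DMF, rt
Reagents that add atoms: none
Why: Carboxylate alkylation (SN2 at the allylic carbon) forms the hindered ester without attack at the shielded carbonyl.

Step 5
Reactants: 7 allyl 2,4-bis(benzyloxy)-5,6-dimethylbenzoate
Product: 9 2-oxoethyl 2,4-bis(benzyloxy)-5,6-dimethylbenzoate, via vicinal diol 8 (not isolated)
Conditions: K2OsO4·2H2O (cat.), NaIO4, 2,6-lutidine, dioxane–H2O, rt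
Reagents that add atoms: sodium periodate, [Na+].[O-]I(=O)(=O)=O; water, O
Why: Lemieux–Johnson cleavage of the terminal alkene (dihydroxylation, then periodate glycol cleavage) is milder toward benzyl ethers than ozone; the aldehyde is dried azeotropically and used at once.

Step 6
Reactants: 10 (R)-4-benzyl-3-propionyl-1,3-oxazolidin-2-one; 9 2-oxoethyl 2,4-bis(benzyloxy)-5,6-dimethylbenzoate
Product: 12 (2R,3R)-4-[(4R)-4-benzyl-2-oxo-1,3-oxazolidin-3-yl]-2-hydroxy-3-methyl-4-oxobutyl 2,4-bis(benzyloxy)-5,6-dimethylbenzoate, via dibutylboron Z-enolate 11 (not isolated)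
Conditions: Bu2BOTf, i-Pr2NEt, CH2Cl2, −78 → 0 °C; then 9, −78 → 0 °C; pH 7 buffer, MeOH, H2O2, 0 °C
Reagents that add atoms: none
Why: Evans syn aldol; the Z boron enolate reacts through a closed Zimmerman–Traxler chair with the auxiliary carbonyl turned away from the enolate oxygen, so the benzyl group of the (R)-auxiliary dictates the face and sets the C4 methyl centre as required for (4S) in 30, together with a syn C3 carbinol that is oxidised later.

Step 7
Reactants: 12 (2R,3R)-4-[(4R)-4-benzyl-2-oxo-1,3-oxazolidin-3-yl]-2-hydroxy-3-methyl-4-oxobutyl 2,4-bis(benzyloxy)-5,6-dimethylbenzoate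
Product: 13 (2R,3R)-2-hydroxy-4-[methoxy(methyl)amino]-3-methyl-4-oxobutyl 2,4-bis(benzyloxy)-5,6-dimethylbenzoate
Conditions: MeNHOMe·HCl, AlMe3, CH2Cl2, −20 → 0 °C
Reagents that add atoms: N,O-dimethylhydroxylamine hydrochloride, CNOC.Cl
Why: Weinreb transamination of an Evans aldol adduct; the aluminium alkoxide of the free C3 hydroxyl directs the amide to the exocyclic carbonyl, and the doubly ortho-substituted benzoate is too hindered for aminolysis at this temperature.

Step 8
Reactants: 13 (2R,3R)-2-hydroxy-4-[methoxy(methyl)amino]-3-methyl-4-oxobutyl 2,4-bis(benzyloxy)-5,6-dimethylbenzoate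
Product: 14 (2R,3R)-2-[tert-butyl(dimethyl)silyl]oxy-4-[methoxy(methyl)amino]-3-methyl-4-oxobutyl 2,4-bis(benzyloxy)-5,6-dimethylbenzoate
Conditions: TBSOTf, 2,6-lutidine, CH2Cl2, −78 → 0 °C
Reagents that add atoms: tert-butyldimethylsilyl triflate, CC(C)(C)[Si](C)(C)OS(=O)(=O)C(F)(F)F
Why: Silylation of a hindered secondary alcohol with the silyl triflate and a non-nucleophilic base; the silyl ether blocks retro-aldol and masks C3 until the arene is complete.

Step 9
Reactants: 14 (2R,3R)-2-[tert-butyl(dimethyl)silyl]oxy-4-[methoxy(methyl)amino]-3-methyl-4-oxobutyl 2,4-bis(benzyloxy)-5,6-dimethylbenzoate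
Product: 15 (2R,3R)-2-[tert-butyl(dimethyl)silyl]oxy-3-methyl-4-oxobutyl 2,4-bis(benzyloxy)-5,6-dimethylbenzoate
Conditions: i-Bu2AlH, THF, −78 °C; aq. potassium sodium tartrate
Reagents that add atoms: none
Why: Hydride reduction of a Weinreb amide stops at the aldehyde stage and is much faster at −78 °C than attack on the mesitoate-like ester; the aldehyde is used without chromatography to protect its α-centre.

Step 10
Reactants: 16 2,2,6-trimethyl-4H-1,3-dioxin-4-one; 17 propionyl chloride
Product: 19 2,2-dimethyl-6-(2-oxobutyl)-4H-1,3-dioxin-4-one, via lithium dienolate 18 (not isolated)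
Conditions: LiN(SiMe3)2, THF, −78 °C (2 equiv of 16 and base); then 17, −78 °C; aq. NH4Cl
Reagents that add atoms: none
Why: γ-C-Acylation (crossed Claisen) of the dioxinone dienolate with an acid chloride; the second equivalent of dienolate takes up the acidic proton of the product.

Step 11
Reactants: 19 2,2-dimethyl-6-(2-oxobutyl)-4H-1,3-dioxin-4-one; 15 (2R,3R)-2-[tert-butyl(dimethyl)silyl]oxy-3-methyl-4-oxobutyl 2,4-bis(benzyloxy)-5,6-dimethylbenzoate
Product: 21 (2R,3S)-2-[tert-butyl(dimethyl)silyl]oxy-7-(2,2-dimethyl-4-oxo-4H-1,3-dioxin-6-yl)-4-hydroxy-3,5-dimethyl-6-oxoheptyl 2,4-bis(benzyloxy)-5,6-dimethylbenzoate (mixture of epimers at the carbinol and the adjacent methyl-bearing carbon), via dilithium dianion 20 (not isolated)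
Conditions: LiN(i-Pr)2 (2.1 equiv), THF, −78 → −40 °C; then 15, −78 °C; AcOH, −78 °C
Reagents that add atoms: none
Why: Weiler-type dianion aldol; the second deprotonation occurs at the ethyl CH2 and this most basic carbon adds to the aldehyde faster than it enolises it, forming the C5–C4a bond; both new centres are destroyed in step 12, so no diastereocontrol is needed.

Step 12
Reactants: 21 (2R,3S)-2-[tert-butyl(dimethyl)silyl]oxy-7-(2,2-dimethyl-4-oxo-4H-1,3-dioxin-6-yl)-4-hydroxy-3,5-dimethyl-6-oxoheptyl 2,4-bis(benzyloxy)-5,6-dimethylbenzoate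
Product: 22 (2R,3R)-2-[tert-butyl(dimethyl)silyl]oxy-7-(2,2-dimethyl-4-oxo-4H-1,3-dioxin-6-yl)-3,5-dimethyl-4,6-dioxoheptyl 2,4-bis(benzyloxy)-5,6-dimethylbenzoate (keto–enol mixture, C5 unassigned)
Conditions: Dess–Martin periodinane, CH2Cl2, 0 °C → rt
Reagents that add atoms: none
Why: Dess–Martin oxidation of a β-hydroxy ketone to the β-diketone is non-basic, so neither retro-aldol nor enolisation toward C4 is opened; the product is taken on with minimal handling.

Step 13
Reactants: 22 (2R,3R)-2-[tert-butyl(dimethyl)silyl]oxy-7-(2,2-dimethyl-4-oxo-4H-1,3-dioxin-6-yl)-3,5-dimethyl-4,6-dioxoheptyl 2,4-bis(benzyloxy)-5,6-dimethylbenzoate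
Product: 24 (2R,3S)-2-[tert-butyl(dimethyl)silyl]oxy-3-(7-hydroxy-2,2,6-trimethyl-4-oxo-4H-1,3-benzodioxin-5-yl)butyl 2,4-bis(benzyloxy)-5,6-dimethylbenzoate, via cyclic aldol carbinol 23 (not isolated)
Conditions: Et3N, CH2Cl2, rt; then PPTS, 4 Å MS, rt
Reagents that add atoms: none
Why: Et3N removes a C7 proton, which lies between the C6 ketone and the dioxinone enol ether, and the resulting dienolate adds through its α-carbon C8a to the C4a ketone. This is a 6-(enolexo)-exo-trig aldol that closes ring A through C8a, C8, C7, C6, C5 and C4a and gives carbinol 23. E1cB loss of the C4a hydroxyl (C8a–H is α to the dioxinone carbonyl; PPTS completes it if it stalls) and enolisation of the C6 ketone through C5–H then aromatise the ring. The closest known reaction type is the amine-induced aromatisation of diketo-dioxinones to isopropylidene-protected resorcylates, a laboratory form of polyketide aldol cyclisation. No stereocentre is created, since the carbinol and C5 centres of 23 disappear on aromatisation. The step needs C-aldol selectivity over O-cyclisation to a pyranone and over Claisen attack of C5 on C1; at room temperature the dioxinone neither fragments to an acylketene nor accepts nucleophiles at C1, which leaves the aldol as the open channel. Et3N can remove only the β-dicarbonyl protons at C7 and C5 and later C8a–H, and the diketone enolises across C5 and not toward C4, so C4 is not epimerised and the C3 silyloxy group is not eliminated. C1 and the C8 oxygen emerge tied in the dioxinone, which leaves the C6 hydroxyl as the only free phenol.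

Step 14
Reactants: 24 (2R,3S)-2-[tert-butyl(dimethyl)silyl]oxy-3-(7-hydroxy-2,2,6-trimethyl-4-oxo-4H-1,3-benzodioxin-5-yl)butyl 2,4-bis(benzyloxy)-5,6-dimethylbenzoate
Product: 25 (2R,3S)-2-[tert-butyl(dimethyl)silyl]oxy-3-(7-methoxy-2,2,6-trimethyl-4-oxo-4H-1,3-benzodioxin-5-yl)butyl 2,4-bis(benzyloxy)-5,6-dimethylbenzoate
Conditions: MeI, K2CO3, acetone, rt
Reagents that add atoms: iodomethane, CI
Why: Williamson methylation of the single free phenol; carbonate in acetone offers no nucleophile that could open the dioxinone and cannot deprotonate the benzylic C4–H.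

Step 15
Reactants: 25 (2R,3S)-2-[tert-butyl(dimethyl)silyl]oxy-3-(7-methoxy-2,2,6-trimethyl-4-oxo-4H-1,3-benzodioxin-5-yl)butyl 2,4-bis(benzyloxy)-5,6-dimethylbenzoate
Product: 26 (2R,3S)-2-hydroxy-3-(7-methoxy-2,2,6-trimethyl-4-oxo-4H-1,3-benzodioxin-5-yl)butyl 2,4-bis(benzyloxy)-5,6-dimethylbenzoate
Conditions: HF·pyridine, pyridine, THF, 0 °C → rt
Reagents that add atoms: none
Why: Fluoride desilylation under buffered, non-basic conditions; no alkoxide is formed, so the liberated C3 hydroxyl should neither add to the dioxinone carbonyl nor take over the hindered aroyl group from C9.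

Step 16
Reactants: 26 (2R,3S)-2-hydroxy-3-(7-methoxy-2,2,6-trimethyl-4-oxo-4H-1,3-benzodioxin-5-yl)butyl 2,4-bis(benzyloxy)-5,6-dimethylbenzoate
Product: 27 (3S)-3-(7-methoxy-2,2,6-trimethyl-4-oxo-4H-1,3-benzodioxin-5-yl)-2-oxobutyl 2,4-bis(benzyloxy)-5,6-dimethylbenzoate
Conditions: Dess–Martin periodinane, CH2Cl2, 0 °C → rt
Reagents that add atoms: none
Why: Dess–Martin oxidation of the secondary alcohol without base; enolisation toward C4 would put a tetrasubstituted enol next to a doubly ortho-substituted arene and is disfavoured by allylic strain, and 27 is taken directly into step 17.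

Step 17
Reactants: 27 (3S)-3-(7-methoxy-2,2,6-trimethyl-4-oxo-4H-1,3-benzodioxin-5-yl)-2-oxobutyl 2,4-bis(benzyloxy)-5,6-dimethylbenzoate
Product: 29 [(3R,4S)-3,8-dihydroxy-6-methoxy-4,5-dimethyl-1-oxo-3,4-dihydro-1H-isochromen-3-yl]methyl 2,4-bis(benzyloxy)-5,6-dimethylbenzoate, via open keto acid 28 (not isolated)
Conditions: 2 M aq. HCl–THF, 45 °C
Reagents that add atoms: water, O
Why: Acid-catalysed hydrolysis of the aryl acylal releases acetone, the C8 phenol and the C1 acid, and the acid adds to the electrophilic α-acyloxy ketone (ring-chain tautomerism of a 2-(2-oxoalkyl)benzoic acid) to give the six-membered lactol. C3 settles under thermodynamic control with its hydroxyl axial and anti to the C4 methyl, which is the (3R) configuration; the water-rich medium works against dehydration to the isocoumarin.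

Step 18
Reactants: 29 [(3R,4S)-3,8-dihydroxy-6-methoxy-4,5-dimethyl-1-oxo-3,4-dihydro-1H-isochromen-3-yl]methyl 2,4-bis(benzyloxy)-5,6-dimethylbenzoate
Product: 30 [(3R,4S)-3,8-dihydroxy-6-methoxy-4,5-dimethyl-1-oxo-3,4-dihydro-1H-isochromen-3-yl]methyl 2,4-dihydroxy-5,6-dimethylbenzoate
Conditions: H2 (1 atm), 10% Pd/C, EtOAc, rt
Reagents that add atoms: none
Why: Hydrogenolysis of the two aryl benzyl ethers under neutral conditions; the molecule has no other benzylic C–O bond, and lactol, ester and C4 are not affected.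

## Compound list

1 | 4,5-dimethylresorcinol (4,5-dimethylbenzene-1,3-diol) | Oc1cc(O)c(C)c(C)c1 | starting material
2 | (2,4-dihydroxy-5,6-dimethylbenzylidene)dimethyliminium chloride | C[N+](C)=Cc1c(O)cc(O)c(C)c1C.[Cl-] | intermediate
3 | 2,4-dihydroxy-5,6-dimethylbenzaldehyde | O=Cc1c(O)cc(O)c(C)c1C | intermediate
4 | 2,4-bis(benzyloxy)-5,6-dimethylbenzaldehyde | O=Cc1c(OCc2ccccc2)cc(OCc2ccccc2)c(C)c1C | intermediate
5 | 2,4-bis(benzyloxy)-5,6-dimethylbenzoic acid | OC(=O)c1c(OCc2ccccc2)cc(OCc2ccccc2)c(C)c1C | intermediate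
6 | allyl bromide (3-bromoprop-1-ene) | C=CCBr | starting material
7 | allyl 2,4-bis(benzyloxy)-5,6-dimethylbenzoate | C=CCOC(=O)c1c(OCc2ccccc2)cc(OCc2ccccc2)c(C)c1C | intermediate
8 | 2,3-dihydroxypropyl 2,4-bis(benzyloxy)-5,6-dimethylbenzoate (racemic) | OCC(O)COC(=O)c1c(OCc2ccccc2)cc(OCc2ccccc2)c(C)c1C | intermediate
9 | 2-oxoethyl 2,4-bis(benzyloxy)-5,6-dimethylbenzoate | O=CCOC(=O)c1c(OCc2ccccc2)cc(OCc2ccccc2)c(C)c1C | intermediate
10 | (R)-4-benzyl-3-propionyl-1,3-oxazolidin-2-one | CCC(=O)N1[C@H](Cc2ccccc2)COC1=O | starting material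
11 | dibutylboron (Z)-enolate of 10 | C/C=C(\OB(CCCC)CCCC)N1[C@H](Cc2ccccc2)COC1=O | intermediate
12 | (2R,3R)-4-[(4R)-4-benzyl-2-oxo-1,3-oxazolidin-3-yl]-2-hydroxy-3-methyl-4-oxobutyl 2,4-bis(benzyloxy)-5,6-dimethylbenzoate | O=C1OC[C@@H](Cc2ccccc2)N1C(=O)[C@H](C)[C@@H](O)COC(=O)c1c(OCc2ccccc2)cc(OCc2ccccc2)c(C)c1C | intermediate
13 | (2R,3R)-2-hydroxy-4-[methoxy(methyl)amino]-3-methyl-4-oxobutyl 2,4-bis(benzyloxy)-5,6-dimethylbenzoate | CON(C)C(=O)[C@H](C)[C@@H](O)COC(=O)c1c(OCc2ccccc2)cc(OCc2ccccc2)c(C)c1C | intermediate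
14 | (2R,3R)-2-[tert-butyl(dimethyl)silyl]oxy-4-[methoxy(methyl)amino]-3-methyl-4-oxobutyl 2,4-bis(benzyloxy)-5,6-dimethylbenzoate | CON(C)C(=O)[C@H](C)[C@@H](O[Si](C)(C)C(C)(C)C)COC(=O)c1c(OCc2ccccc2)cc(OCc2ccccc2)c(C)c1C | intermediate
15 | (2R,3R)-2-[tert-butyl(dimethyl)silyl]oxy-3-methyl-4-oxobutyl 2,4-bis(benzyloxy)-5,6-dimethylbenzoate | O=C[C@H](C)[C@@H](O[Si](C)(C)C(C)(C)C)COC(=O)c1c(OCc2ccccc2)cc(OCc2ccccc2)c(C)c1C | intermediate
16 | 2,2,6-trimethyl-4H-1,3-dioxin-4-one | CC1=CC(=O)OC(C)(C)O1 | starting material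
17 | propionyl chloride | CCC(=O)Cl | starting material
18 | lithium dienolate of 16 (lithium 2,2-dimethyl-6-methylidene-6H-1,3-dioxin-4-olate) | [Li]OC1=CC(=C)OC(C)(C)O1 | intermediate
19 | 2,2-dimethyl-6-(2-oxobutyl)-4H-1,3-dioxin-4-one | CCC(=O)CC1=CC(=O)OC(C)(C)O1 | intermediate
20 | dilithium dianion of 19 (dienolate oxygen and ketone enolate oxygen lithiated) | CC=C(O[Li])C=C1C=C(O[Li])OC(C)(C)O1 | intermediate
21 | (2R,3S)-2-[tert-butyl(dimethyl)silyl]oxy-7-(2,2-dimethyl-4-oxo-4H-1,3-dioxin-6-yl)-4-hydroxy-3,5-dimethyl-6-oxoheptyl 2,4-bis(benzyloxy)-5,6-dimethylbenzoate (epimers at C4 and C5 of the heptyl chain) | CC1(C)OC(=O)C=C(CC(=O)C(C)C(O)[C@H](C)[C@@H](O[Si](C)(C)C(C)(C)C)COC(=O)c2c(OCc3ccccc3)cc(OCc3ccccc3)c(C)c2C)O1 | intermediate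
22 | (2R,3R)-2-[tert-butyl(dimethyl)silyl]oxy-7-(2,2-dimethyl-4-oxo-4H-1,3-dioxin-6-yl)-3,5-dimethyl-4,6-dioxoheptyl 2,4-bis(benzyloxy)-5,6-dimethylbenzoate (C5 of the heptyl chain unassigned) | CC1(C)OC(=O)C=C(CC(=O)C(C)C(=O)[C@H](C)[C@@H](O[Si](C)(C)C(C)(C)C)COC(=O)c2c(OCc3ccccc3)cc(OCc3ccccc3)c(C)c2C)O1 | intermediate
23 | (2R,3R)-2-[tert-butyl(dimethyl)silyl]oxy-3-(5-hydroxy-2,2,6-trimethyl-4,7-dioxo-5,6,7,8-tetrahydro-4H-1,3-benzodioxin-5-yl)butyl 2,4-bis(benzyloxy)-5,6-dimethylbenzoate (ring carbinol and adjacent methyl centre unassigned) | CC1(C)OC(=O)C2=C(O1)CC(=O)C(C)C2(O)[C@H](C)[C@@H](O[Si](C)(C)C(C)(C)C)COC(=O)c1c(OCc2ccccc2)cc(OCc2ccccc2)c(C)c1C | intermediate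
24 | (2R,3S)-2-[tert-butyl(dimethyl)silyl]oxy-3-(7-hydroxy-2,2,6-trimethyl-4-oxo-4H-1,3-benzodioxin-5-yl)butyl 2,4-bis(benzyloxy)-5,6-dimethylbenzoate | CC1(C)OC(=O)c2c(O1)cc(O)c(C)c2[C@H](C)[C@@H](O[Si](C)(C)C(C)(C)C)COC(=O)c1c(OCc3ccccc3)cc(OCc3ccccc3)c(C)c1C | intermediate
25 | (2R,3S)-2-[tert-butyl(dimethyl)silyl]oxy-3-(7-methoxy-2,2,6-trimethyl-4-oxo-4H-1,3-benzodioxin-5-yl)butyl 2,4-bis(benzyloxy)-5,6-dimethylbenzoate | CC1(C)OC(=O)c2c(O1)cc(OC)c(C)c2[C@H](C)[C@@H](O[Si](C)(C)C(C)(C)C)COC(=O)c1c(OCc3ccccc3)cc(OCc3ccccc3)c(C)c1C | intermediate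
26 | (2R,3S)-2-hydroxy-3-(7-methoxy-2,2,6-trimethyl-4-oxo-4H-1,3-benzodioxin-5-yl)butyl 2,4-bis(benzyloxy)-5,6-dimethylbenzoate | CC1(C)OC(=O)c2c(O1)cc(OC)c(C)c2[C@H](C)[C@@H](O)COC(=O)c1c(OCc3ccccc3)cc(OCc3ccccc3)c(C)c1C | intermediate
27 | (3S)-3-(7-methoxy-2,2,6-trimethyl-4-oxo-4H-1,3-benzodioxin-5-yl)-2-oxobutyl 2,4-bis(benzyloxy)-5,6-dimethylbenzoate | CC1(C)OC(=O)c2c(O1)cc(OC)c(C)c2[C@H](C)C(=O)COC(=O)c1c(OCc3ccccc3)cc(OCc3ccccc3)c(C)c1C | intermediate
28 | 2-[(2S)-4-{[2,4-bis(benzyloxy)-5,6-dimethylbenzoyl]oxy}-3-oxobutan-2-yl]-6-hydroxy-4-methoxy-3-methylbenzoic acid | COc1cc(O)c(C(=O)O)c(c1C)[C@H](C)C(=O)COC(=O)c1c(OCc2ccccc2)cc(OCc2ccccc2)c(C)c1C | intermediate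
29 | [(3R,4S)-3,8-dihydroxy-6-methoxy-4,5-dimethyl-1-oxo-3,4-dihydro-1H-isochromen-3-yl]methyl 2,4-bis(benzyloxy)-5,6-dimethylbenzoate | COc1cc(O)c2c(c1C)[C@H](C)[C@](O)(COC(=O)c1c(OCc3ccccc3)cc(OCc3ccccc3)c(C)c1C)OC2=O | intermediate
30 | [(3R,4S)-3,8-dihydroxy-6-methoxy-4,5-dimethyl-1-oxo-3,4-dihydro-1H-isochromen-3-yl]methyl 2,4-dihydroxy-5,6-dimethylbenzoate | COc1cc(O)c2c(c1C)[C@H](C)[C@](O)(COC(=O)c1c(O)cc(O)c(C)c1C)OC2=O | target

## Step count and least certain steps

Total: 18 steps. Longest linear sequence: 17 steps (steps 1–9 and 11–18, from 1); step 10 is a one-step branch.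

**Step 13 (key step).** The C8a–C4a closure has to take place on a ketone flanked by two branched carbons. If it is slow, O-cyclisation to a pyranone, stalling at the carbinol stage or slow decomposition of the diketone can take over.
Fallback, from 22 to 30: the same bond is formed on an open-chain triketo ester.
- Heating 22 in toluene with benzyl alcohol should release the acylketene and give benzyl (8R,9R)-10-{[2,4-bis(benzyloxy)-5,6-dimethylbenzoyl]oxy}-9-{[tert-butyl(dimethyl)silyl]oxy}-6,8-dimethyl-3,5,7-trioxodecanoate F1.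
- Cs2CO3 in MeOH at 0 °C, then AcOH, should aromatise it to the benzyl 2,4-dihydroxy-5-methylbenzoate F2 carrying the side chain at position 6.
- MeI/K2CO3 should methylate the non-chelated hydroxyl para to the ester and give the benzyl 2-hydroxy-4-methoxy ester F3.
- HF·pyridine should give the C3 alcohol F4, and Dess–Martin periodinane the C3 ketone F5.
- Hydrogenolysis over Pd/C removes the benzyl ester and both benzyl ethers; the acid closes on the ketone and the route ends at 30.
This fallback gives up the automatic differentiation of the two ring A oxygens and relies on chelation of the C8 hydroxyl instead.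

**Step 11.** Proton transfer from the α-branched aldehyde to the dianion would erode C4 and return 19. Retro-aldol or silyl migration in the lithium aldolate is the second risk.
Fallback, from 19 and 15 to 21: 19 is converted with Me3SiOTf/Et3N into the bis(trimethylsilyl) trienol ether 2,2-dimethyl-4-(trimethylsilyloxy)-6-[2-(trimethylsilyloxy)but-2-en-1-ylidene]-6H-1,3-dioxine F6. F6 should add through its terminal carbon to 15 under BF3·OEt2 at −78 °C (vinylogous Mukaiyama aldol) and give 21 after aqueous work-up.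

**Step 17.** Hydrolysis of the benzodioxinone may be too slow at temperatures that still exclude acid-catalysed enolisation toward C4 and dehydration of the lactol to an isocoumarin.
Fallback, from 25 to 29: the carboxyl is unmasked under neutral conditions.
- Sodium allyloxide (allyl alcohol, NaH, THF, 0 °C) should open the dioxinone of 25 to the allyl 2-hydroxy-4-methoxy-5-methylbenzoate F7 with the silylated side chain.
- HF·pyridine should give the alcohol F8, and Dess–Martin periodinane the ketone F9.
- Pd(PPh3)4 (zerovalent palladium) with PhSiH3 removes the allyl group without acid or base, and the liberated acid closes on the ketone to give 29.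

**Step 6.** The α-acyloxy aldehyde 9 may hydrate or oligomerise, which lowers conversion in the boron aldol.
Fallback, from 10 to 14: the ester is attached after the aldol.
- Enolate 11 is combined with commercial 2-[(4-methoxybenzyl)oxy]acetaldehyde to give (4R)-4-benzyl-3-[(2R,3R)-3-hydroxy-4-[(4-methoxybenzyl)oxy]-2-methylbutanoyl]-1,3-oxazolidin-2-one F10.
- Transamination as in step 7 gives the Weinreb amide F11, and silylation as in step 8 the silyl ether F12.
- DDQ removes the 4-methoxybenzyl group and gives (2R,3R)-3-{[tert-butyl(dimethyl)silyl]oxy}-4-hydroxy-N-methoxy-N,2-dimethylbutanamide F13.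
- Mitsunobu esterification of F13 with acid 5 (PPh3, DIAD), in which the hindered carboxylate is the nucleophile, gives 14.

**Step 7.** Migration of the aroyl group to the neighbouring aluminium alkoxide, or ring-opening of the oxazolidinone, may compete with transamination.
Fallback, from 12 to 15: the auxiliary is removed by reduction. Silylation of 12 (TBSOTf, 2,6-lutidine) gives the silylated imide F14. LiBH4 in wet THF at 0 °C cleaves the auxiliary to (2R,3S)-2-{[tert-butyl(dimethyl)silyl]oxy}-4-hydroxy-3-methylbutyl 2,4-bis(benzyloxy)-5,6-dimethylbenzoate F15. Dess–Martin oxidation of F15 gives 15.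

## Further compounds

F1 | step 13 | benzyl (8R,9R)-10-{[2,4-bis(benzyloxy)-5,6-dimethylbenzoyl]oxy}-9-{[tert-butyl(dimethyl)silyl]oxy}-6,8-dimethyl-3,5,7-trioxodecanoate | O=C(CC(=O)CC(=O)C(C)C(=O)[C@H](C)[C@@H](O[Si](C)(C)C(C)(C)C)COC(=O)c1c(OCc2ccccc2)cc(OCc2ccccc2)c(C)c1C)OCc1ccccc1
F2 | step 13 | benzyl 6-[(2S,3R)-4-{[2,4-bis(benzyloxy)-5,6-dimethylbenzoyl]oxy}-3-{[tert-butyl(dimethyl)silyl]oxy}butan-2-yl]-2,4-dihydroxy-5-methylbenzoate | O=C(OCc1ccccc1)c1c(O)cc(O)c(C)c1[C@H](C)[C@@H](O[Si](C)(C)C(C)(C)C)COC(=O)c1c(OCc2ccccc2)cc(OCc2ccccc2)c(C)c1C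
F3 | step 13 | benzyl 6-[(2S,3R)-4-{[2,4-bis(benzyloxy)-5,6-dimethylbenzoyl]oxy}-3-{[tert-butyl(dimethyl)silyl]oxy}butan-2-yl]-2-hydroxy-4-methoxy-5-methylbenzoate | O=C(OCc1ccccc1)c1c(O)cc(OC)c(C)c1[C@H](C)[C@@H](O[Si](C)(C)C(C)(C)C)COC(=O)c1c(OCc2ccccc2)cc(OCc2ccccc2)c(C)c1C
F4 | step 13 | benzyl 6-[(2S,3R)-4-{[2,4-bis(benzyloxy)-5,6-dimethylbenzoyl]oxy}-3-hydroxybutan-2-yl]-2-hydroxy-4-methoxy-5-methylbenzoate | O=C(OCc1ccccc1)c1c(O)cc(OC)c(C)c1[C@H](C)[C@@H](O)COC(=O)c1c(OCc2ccccc2)cc(OCc2ccccc2)c(C)c1C
F5 | step 13 | benzyl 6-[(2S)-4-{[2,4-bis(benzyloxy)-5,6-dimethylbenzoyl]oxy}-3-oxobutan-2-yl]-2-hydroxy-4-methoxy-5-methylbenzoate | O=C(OCc1ccccc1)c1c(O)cc(OC)c(C)c1[C@H](C)C(=O)COC(=O)c1c(OCc2ccccc2)cc(OCc2ccccc2)c(C)c1C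
F6 | step 11 | 2,2-dimethyl-4-(trimethylsilyloxy)-6-[2-(trimethylsilyloxy)but-2-en-1-ylidene]-6H-1,3-dioxine | CC=C(O[Si](C)(C)C)C=C1C=C(O[Si](C)(C)C)OC(C)(C)O1
F7 | step 17 | allyl 6-[(2S,3R)-4-{[2,4-bis(benzyloxy)-5,6-dimethylbenzoyl]oxy}-3-{[tert-butyl(dimethyl)silyl]oxy}butan-2-yl]-2-hydroxy-4-methoxy-5-methylbenzoate | C=CCOC(=O)c1c(O)cc(OC)c(C)c1[C@H](C)[C@@H](O[Si](C)(C)C(C)(C)C)COC(=O)c1c(OCc2ccccc2)cc(OCc2ccccc2)c(C)c1C
F8 | step 17 | allyl 6-[(2S,3R)-4-{[2,4-bis(benzyloxy)-5,6-dimethylbenzoyl]oxy}-3-hydroxybutan-2-yl]-2-hydroxy-4-methoxy-5-methylbenzoate | C=CCOC(=O)c1c(O)cc(OC)c(C)c1[C@H](C)[C@@H](O)COC(=O)c1c(OCc2ccccc2)cc(OCc2ccccc2)c(C)c1C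
F9 | step 17 | allyl 6-[(2S)-4-{[2,4-bis(benzyloxy)-5,6-dimethylbenzoyl]oxy}-3-oxobutan-2-yl]-2-hydroxy-4-methoxy-5-methylbenzoate | C=CCOC(=O)c1c(O)cc(OC)c(C)c1[C@H](C)C(=O)COC(=O)c1c(OCc2ccccc2)cc(OCc2ccccc2)c(C)c1C
F10 | step 6 | (4R)-4-benzyl-3-[(2R,3R)-3-hydroxy-4-[(4-methoxybenzyl)oxy]-2-methylbutanoyl]-1,3-oxazolidin-2-one | O=C1OC[C@@H](Cc2ccccc2)N1C(=O)[C@H](C)[C@@H](O)COCc1ccc(OC)cc1
F11 | step 6 | (2R,3R)-3-hydroxy-N-methoxy-4-[(4-methoxybenzyl)oxy]-N,2-dimethylbutanamide | CON(C)C(=O)[C@H](C)[C@@H](O)COCc1ccc(OC)cc1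
F12 | step 6 | (2R,3R)-3-{[tert-butyl(dimethyl)silyl]oxy}-N-methoxy-4-[(4-methoxybenzyl)oxy]-N,2-dimethylbutanamide | CON(C)C(=O)[C@H](C)[C@@H](O[Si](C)(C)C(C)(C)C)COCc1ccc(OC)cc1
F13 | step 6 | (2R,3R)-3-{[tert-butyl(dimethyl)silyl]oxy}-4-hydroxy-N-methoxy-N,2-dimethylbutanamide | CON(C)C(=O)[C@H](C)[C@@H](O[Si](C)(C)C(C)(C)C)CO
F14 | step 7 | (2R,3R)-4-[(4R)-4-benzyl-2-oxo-1,3-oxazolidin-3-yl]-2-{[tert-butyl(dimethyl)silyl]oxy}-3-methyl-4-oxobutyl 2,4-bis(benzyloxy)-5,6-dimethylbenzoate | O=C1OC[C@@H](Cc2ccccc2)N1C(=O)[C@H](C)[C@@H](O[Si](C)(C)C(C)(C)C)COC(=O)c1c(OCc2ccccc2)cc(OCc2ccccc2)c(C)c1C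
F15 | step 7 | (2R,3S)-2-{[tert-butyl(dimethyl)silyl]oxy}-4-hydroxy-3-methylbutyl 2,4-bis(benzyloxy)-5,6-dimethylbenzoate | OC[C@H](C)[C@@H](O[Si](C)(C)C(C)(C)C)COC(=O)c1c(OCc2ccccc2)cc(OCc2ccccc2)c(C)c1C
A1 | alternative 1 | benzyl 2-(benzyloxy)-6-[(2S)-3-(hydroxymethyl)but-3-en-2-yl]-4-methoxy-5-methylbenzoate | COc1cc(OCc2ccccc2)c(C(=O)OCc2ccccc2)c(c1C)[C@H](C)C(=C)CO
A2 | alternative 1 | 2,2-dimethyl-6-(3-methyl-2,4-dioxopentyl)-4H-1,3-dioxin-4-one | CC(=O)C(C)C(=O)CC1=CC(=O)OC(C)(C)O1
A3 | alternative 1 | 2,4-dihydroxy-5,6-dimethylbenzoate ester of A1 at its primary hydroxyl | COc1cc(OCc2ccccc2)c(C(=O)OCc2ccccc2)c(c1C)[C@H](C)C(=C)COC(=O)c1c(O)cc(O)c(C)c1C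
A4 | alternative 2 | [(3S)-7-(benzyloxy)-2-hydroxy-5-methoxy-3,4-dimethyl-1-oxo-2,3-dihydro-1H-inden-2-yl]methyl 2,4-bis(benzyloxy)-5,6-dimethylbenzoate (C2 unassigned) | COc1cc(OCc3ccccc3)c2c(c1C)[C@H](C)C(O)(COC(=O)c1c(OCc3ccccc3)cc(OCc3ccccc3)c(C)c1C)C2=O
A5 | alternative 2 | [(3R,4S)-8-(benzyloxy)-3-hydroxy-6-methoxy-4,5-dimethyl-1-oxo-3,4-dihydro-1H-isochromen-3-yl]methyl 2,4-bis(benzyloxy)-5,6-dimethylbenzoate | COc1cc(OCc3ccccc3)c2c(c1C)[C@H](C)[C@](O)(COC(=O)c1c(OCc3ccccc3)cc(OCc3ccccc3)c(C)c1C)OC2=O
A6 | alternative 3 | 1,3-dimethoxy-1-(trimethylsilyloxy)penta-1,3-diene | CC=C(OC)C=C(OC)O[Si](C)(C)C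
A7 | alternative 3 | tert-butyl (4S,5S)-6-{[2,4-bis(benzyloxy)-5,6-dimethylbenzoyl]oxy}-5-{[tert-butyl(dimethyl)silyl]oxy}-4-methylhex-2-ynoate | CC(C)(C)OC(=O)C#C[C@H](C)[C@H](O[Si](C)(C)C(C)(C)C)COC(=O)c1c(OCc2ccccc2)cc(OCc2ccccc2)c(C)c1C
A8 | alternative 3 | tert-butyl 6-[(2S,3S)-4-{[2,4-bis(benzyloxy)-5,6-dimethylbenzoyl]oxy}-3-{[tert-butyl(dimethyl)silyl]oxy}butan-2-yl]-2-hydroxy-4-methoxy-5-methylbenzoate | COc1cc(O)c(C(=O)OC(C)(C)C)c(c1C)[C@H](C)[C@H](O[Si](C)(C)C(C)(C)C)COC(=O)c1c(OCc2ccccc2)cc(OCc2ccccc2)c(C)c1C
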